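If one charge of starting material goes through a tank, a tube or a closed flask, the tank holds it at one steady level while it reacts, whereas the tube and the flask take it down through the same falling levels. Closing to the ring uses one molecule at a time (0.095 s⁻¹), while the open dimer uses two per turn (0.38 L mol⁻¹ s⁻¹). The ring passes reversibly into the isomer of the product (3.3, 0.18 s⁻¹), and a side step makes the side product.

| setting | Monday's | Saturday's | Wednesday's |
|---|---|---|---|
| starting material | 0.60 M | 0.60 M | 0.60 M |
| remark | a single well-mixed tank run continuously and read at steady state, 2.0 min in it on average | plug flow through a tube for 2.0 min, no back-mixing | a closed flask charged with all of it at once and left for 2.0 min |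
| time |  | 2.0 min | 2.0 min |

1. the set-up with the highest share of ring in all that became ring or open dimer or isomer of the product or side product, at the outlet or at the end ("none" if the first two lie within 2 percentage points) (Monday's / Saturday's / Wednesday's / none)
2. share of ring in all that became ring or open dimer or isomer of the product or side product, at the outlet or at the end, Monday's
3. share of ring in all that became ring or open dimer or isomer of the product or side product, at the outlet or at the end, Saturday's
4. share of ring in all that became ring or open dimer or isomer of the product or side product, at the outlet or at the end, Wednesday's

- in percentages every species weighs as the starting material in it: one open dimer or side product counts as two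
- a doubled species enters its step squared and goes two at a time
- the stated concentrations are those of everything mixed, before any reaction; amounts are the same in each set-up
- run time (Saturday's): 2.0 min

A bench rule of thumb reads the selectivity from the starting rates. In Wednesday's flask, closure over dimerisation at the charged level is 0.208, which sends 17.2% the ring way. But that rule holds while the level stays near the charge, and the half-life of starting material by ring closure alone, 0.12 min, is far shorter than the run of 2.0 min. The level therefore falls, and the ratio grows as it does.

Summed over the complete fall, the closing share is the ratio times the natural logarithm of one plus its inverse, 36.6%. The relaxation half-life of ring and isomer, 2.96 s, is short against the run, so the ring keeps one part in one plus the equilibrium constant, 23.3%. The product, the batch ring share, is 8.52%, reckoned without the side step, and it serves Saturday's tube and Wednesday's flask alike, since both run the same equations for the same time.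

Monday's tank reacts at one steady level, 0.0379 M, where closure takes 76.8%, and the same ring fraction gives 17.9%, above the tube and the flask.

The forecast names Monday's, with 19.5%, 8.5% and 8.5%, on the grounds that the tank “holds the starting material at a low level”. It stands above this reckoning for the tank.

The simulation gives Monday's, with 19.5%, 8.44% and 8.44%.

    starting material → ring (k1 = 0.095 s⁻¹)
    2 starting material → open dimer (k2 = 0.38 L mol⁻¹ s⁻¹)
    ring ⇌ isomer of the product (K3 = 3.3, k3 = 0.18 s⁻¹)
    starting material + ring → side product (k4 = 0.0099 L mol⁻¹ s⁻¹)

Wednesday's flask thus ends at 8.44% against a batch ring share of 8.52%, with 0.441% as side product. The neighbouring flask holds the time and charges 0.24 M of starting material. Its ratio is 0.521, its closing share 55.8%, and its batch ring share 13.0%. Simulated, that flask ends with ring at 12.9%, open dimer at 44.1% and isomer of the product at 42.6%.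

All constants are invented.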